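**Assumption:** the SMILES is taken exactly as written, which is (5R,7R,8R,9S,10S,13S) with H-5 cis to CH3-10, i.e. a cis-fused (5β-H) decalin.

Labdane numbering is used throughout (decalin C1–C10, CH3-20 on C10, CH3-17 on C8, C18/C19 on C4, side chain C11–C16 on C9). β is the face of CH3-20; in the cis-decalin the β-face of ring B is the convex face.

## Retrosynthetic overview

1. The 2,3-dihydrofuran is closed last by Mo-catalysed cycloisomerisation of a C16-OH/C14≡C15 alkynol, which avoids carrying the acid-labile enol ether.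
2. C13 is set by lipase desymmetrisation of a 13,13-bis(hydroxymethyl) spiro-oxolane; the oxolane comes from 5-exo epoxide opening by 9α-OH, and the side chain from vinyl addition plus B-alkyl Suzuki coupling.
3. Ring B functionality is installed on a quinone-derived ring: 9α-OH by convex-face addition, 8α-O by hydroxyl-directed epoxidation and hydride opening, 7β-OH by Rubottom oxidation, then tertiary acetylation.
4. The cis-decalin (C5, C10) comes from a catalytic enantioselective Diels–Alder reaction of 2,6-dimethylbenzoquinone with allylidenecyclopropane; the spirocyclopropane is a latent gem-dimethyl group.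
5. Ring order: B (quinone) → A (Diels–Alder) → oxolane (C9–O–C13) → dihydrofuran.

## Route

Step 1
Reactants: 1 cyclopropyltriphenylphosphonium bromide; 2 acrolein
Product: 4 allylidenecyclopropane, via cyclopropylidenetriphenylphosphorane 3 (not isolated)
Conditions: KOtBu, THF, 0→50 °C; distil
Reagents that add atoms: none
Why: Wittig olefination of the aldehyde by the cyclopropylidene ylide gives the volatile 1,1-disubstituted diene whose tied-back terminus still allows the s-cis conformation; no stereocentre is formed.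

Step 2
Reactants: 4 allylidenecyclopropane; 5 2,6-dimethyl-1,4-benzoquinone
Product: 6 (5R,10S)-cis-fused spirocyclopropyl enedione
Conditions: (R)-o-tolyl-CBS oxazaborolidinium triflimide (10 mol%), CH2Cl2, −78→−40 °C
Reagents that add atoms: none
Why: Catalytic enantioselective Diels–Alder reaction in which the chiral Lewis acid binds the unhindered C6 carbonyl, so the CH2 terminus of the diene bonds to the methyl-bearing β-carbon (C10) and the cyclopropylidene terminus to C5; suprafacial addition makes H-5 and CH3-10 cis and the catalyst shields one enantioface to give (5R,10S) (the catalyst antipode would give the mirror image).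

Step 3
Reactants: 6 (5R,10S)-cis-fused spirocyclopropyl enedione
Product: 7 6α-hydroxy enone
Conditions: NaBH4, CeCl3·7H2O, MeOH, −78 °C
Reagents that add atoms: none
Why: Luche 1,2-reduction of the less hindered carbonyl (C6, flanked by C5-H, not the C9 carbonyl next to quaternary C10), with hydride arriving on the convex β-face to give the 6α-alcohol.

Step 4
Reactants: 7 6α-hydroxy enone; 8 vinylmagnesium bromide
Product: 9 9β-vinyl-6α,9α-diol
Conditions: CeCl3, THF, −78→0 °C (3 equiv of 8)
Reagents that add atoms: none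
Why: Organocerium 1,2-addition to the hindered non-enolisable C9 ketone from the convex β-face (the α-face is blocked by ring A), which sets C9 with 9α-OH and the carbon chain β.

Step 5
Reactants: 9 9β-vinyl-6α,9α-diol
Product: 10 7α,8α-epoxide
Conditions: VO(acac)2 (5 mol%), t-BuOOH, CH2Cl2, 0 °C→rt
Reagents that add atoms: tert-butyl hydroperoxide, CC(C)(C)OO
Why: Hydroxyl-directed vanadium-catalysed epoxidation in which both allylic hydroxyls (6α and 9α) deliver oxygen to the α-face of the trisubstituted C7=C8 bond, setting the C8–O bond α and CH3-17 β; the vinyl group and the ring-A alkene react far more slowly.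

Step 6
Reactants: 10 7α,8α-epoxide
Product: 11 6α,8α,9α-triol
Conditions: LiBHEt3, THF, 0 °C→reflux
Reagents that add atoms: none
Why: SN2 hydride opening of the trisubstituted epoxide at the less substituted C7 leaves the tertiary 8α-hydroxyl with C8 unchanged.

Step 7
Reactants: 11 6α,8α,9α-triol; 12 2-bromoprop-2-en-1-ol
Product: 14 side-chain allylic alcohol, via B-alkyl-9-BBN adduct 13 (not isolated)
Conditions: 9-BBN (excess), THF, rt; then 12, Pd(dppf)Cl2 (5 mol%), AsPh3, Cs2CO3, DMF/H2O, rt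
Reagents that add atoms: none
Why: Anti-Markovnikov hydroboration of the only monosubstituted alkene followed by B-alkyl Suzuki–Miyaura coupling with the vinyl bromide forms the C12–C13 bond; no stereocentre is touched.

Step 8
Reactants: 14 side-chain allylic alcohol
Product: 16 13,13-bis(hydroxymethyl) spiro-oxolane, via 13,16-epoxy alcohol 15 (not isolated)
Conditions: VO(acac)2 (5 mol%), t-BuOOH (1.2 equiv), CH2Cl2, 0 °C; then CSA (10 mol%), rt
Reagents that add atoms: tert-butyl hydroperoxide, CC(C)(C)OO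
Why: Directed epoxidation of the primary allylic alcohol followed by acid-catalysed 5-exo-tet opening at the tertiary epoxide carbon by 9α-OH (faster than 6-exo attack by 8-OH) closes the C9–O–C13 oxolane; C13 carries two identical CH2OH arms, so the epoxide configuration is irrelevant.

Step 9
Reactants: 16 13,13-bis(hydroxymethyl) spiro-oxolane
Product: 18 gem-dimethyl tetraol, via saturated spirocyclopropane 17 (not isolated)
Conditions: H2 (1 atm), PtO2, EtOH, rt; then AcOH, H2 (4 atm), 50 °C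
Reagents that add atoms: none
Why: Catalytic hydrogenation of the cis-alkene and then hydrogenolysis of the least hindered (CH2–CH2) cyclopropane bond converts the spirocyclopropane into the C4 gem-dimethyl group without affecting any stereocentre.

Step 10
Reactants: 18 gem-dimethyl tetraol
Product: 19 (13S)-16-monoacetate
Conditions: lipase (Burkholderia cepacia lipase, Amano PS-IM), vinyl acetate, MTBE, 30 °C
Reagents that add atoms: vinyl acetate, C=COC(C)=O
Why: Lipase-catalysed irreversible transesterification distinguishes the two diastereotopic hydroxymethyl groups and acetylates the pro-S arm, which sets the C13 quaternary stereocentre; the hindered secondary and tertiary hydroxyls are not substrates.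

Step 11
Reactants: 19 (13S)-16-monoacetate
Product: 20 C14 aldehyde
Conditions: TEMPO (10 mol%), PhI(OAc)2, CH2Cl2, rt
Reagents that add atoms: none
Why: Oxoammonium (TEMPO/BAIB) oxidation is selective for the primary alcohol over the hindered 6α-OH and is run at once so that 1,3-acyl migration cannot erode C13.

Step 12
Reactants: 20 C14 aldehyde
Product: 21 alkynyl triol
Conditions: dimethyl (1-diazo-2-oxopropyl)phosphonate, K2CO3, MeOH, 0 °C→rt
Reagents that add atoms: dimethyl (1-diazo-2-oxopropyl)phosphonate, COP(=O)(OC)C(=[N+]=[N-])C(C)=O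
Why: Ohira–Bestmann (Seyferth–Gilbert) homologation of the non-enolisable aldehyde gives the C14≡C15 alkyne, and the same K2CO3/MeOH removes the primary acetate; C13 is untouched.

Step 13
Reactants: 21 alkynyl triol
Product: 22 16-O-TBS ether
Conditions: TBSCl, imidazole, DMF, 0 °C
Reagents that add atoms: tert-butyldimethylsilyl chloride, CC(C)(C)[Si](C)(C)Cl
Why: Silylation is selective for the only primary hydroxyl over the hindered secondary 6-OH and tertiary 8-OH.

Step 14
Reactants: 22 16-O-TBS ether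
Product: 23 8α-hydroxy 6-ketone
Conditions: Dess–Martin periodinane, CH2Cl2, 0 °C→rt
Reagents that add atoms: none
Why: Dess–Martin oxidation of the only secondary alcohol under non-basic conditions avoids retro-aldol cleavage and epimerisation at C5.

Step 15
Reactants: 23 8α-hydroxy 6-ketone
Product: 24 8-O-TMS Δ6 silyl enol ether
Conditions: TMSOTf (2.5 equiv), Et3N, CH2Cl2, −78→0 °C
Reagents that add atoms: trimethylsilyl triflate, C[Si](C)(C)OS(=O)(=O)C(F)(F)F
Why: Soft enolisation silylates the tertiary 8-OH (blocking retro-aldol and β-elimination) and forms the enol ether towards C7 only, because H-5 lies between two quaternary carbons, so C5 is preserved.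

Step 16
Reactants: 24 8-O-TMS Δ6 silyl enol ether
Product: 26 7β,8α-dihydroxy 6-ketone, via bis-TMS ketol 25 (not isolated)
Conditions: mCPBA, hexane/CH2Cl2, −15 °C; then citric acid (cat.), MeOH, rt
Reagents that add atoms: mCPBA, OOC(=O)c1cccc(Cl)c1
Why: Rubottom oxidation in which the peracid attacks the enol ether on the convex β-face, anti to the 8α-silyloxy group and to C4, giving the 7β-oxygen; mild acid methanolysis then removes both TMS groups.

Step 17
Reactants: 26 7β,8α-dihydroxy 6-ketone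
Product: 27 7-O-TBS ether
Conditions: TBSOTf (1.05 equiv), 2,6-lutidine, CH2Cl2, −78 °C
Reagents that add atoms: tert-butyldimethylsilyl triflate, CC(C)(C)[Si](C)(C)OS(=O)(=O)C(F)(F)F
Why: Silyl triflate protects the secondary α-ketol hydroxyl in preference to the more hindered tertiary 8-OH.

Step 18
Reactants: 27 7-O-TBS ether
Product: 28 8α-acetate
Conditions: Ac2O, Sc(OTf)3 (5 mol%), MeCN, −20 °C
Reagents that add atoms: acetic anhydride, CC(=O)OC(C)=O
Why: Lewis-acid-catalysed acylation esterifies the hindered tertiary alcohol with retention at C8 and without base, so the β-oxygenated ketone neither eliminates nor undergoes retro-aldol cleavage.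

Step 19
Reactants: 28 8α-acetate
Product: 29 alkynol
Conditions: HF·pyridine, pyridine/THF, 0 °C→rt
Reagents that add atoms: none
Why: Buffered fluoride desilylation removes both TBS ethers while the tertiary acetate, the α-ketol and C5 are unaffected.

Step 20
Reactants: 29 alkynol
Product: 30 target CNP0275274.1
Conditions: Mo(CO)6 (25 mol%), Et3N, Et2O, hν (350 nm) to pre-form Et3N·Mo(CO)5; then 29, rt, dark
Reagents that add atoms: none
Why: McDonald alkynol cycloisomerisation via a molybdenum vinylidene closes the C16–O–C15 bond endo to give the 2,3-dihydrofuran under non-acidic conditions that spare the enol ether; no stereocentre is affected.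

## Compound list

1 | cyclopropyltriphenylphosphonium bromide | [Br-].C1CC1[P+](c1ccccc1)(c1ccccc1)c1ccccc1 | starting material
2 | acrolein (prop-2-enal) | C=CC=O | starting material
3 | cyclopropylidenetriphenylphosphorane | C1CC1=P(c1ccccc1)(c1ccccc1)c1ccccc1 | intermediate (not isolated)
4 | allylidenecyclopropane (prop-2-en-1-ylidenecyclopropane) | C=CC=C1CC1 | intermediate
5 | 2,6-dimethyl-1,4-benzoquinone | CC1=CC(=O)C=C(C)C1=O | starting material
6 | (5R,10S)-8,10-dimethyl-4-spirocyclopropyl-cis-octalin-2,7-diene-6,9-dione (5β-H; cyclopropane = C18–C19) | CC1=CC(=O)[C@@H]2C3(CC3)C=CC[C@]2(C)C1=O | intermediate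
7 | (6S)-6α-hydroxy-8,10-dimethyl-4-spirocyclopropyl-cis-octalin-2,7-dien-9-one | CC1=C[C@H](O)[C@@H]2C3(CC3)C=CC[C@]2(C)C1=O | intermediate
8 | vinylmagnesium bromide | C=C[Mg]Br | starting material
9 | 9β-vinyl-8,10-dimethyl-4-spirocyclopropyl-cis-octalin-2,7-diene-6α,9α-diol | CC1=C[C@H](O)[C@@H]2C3(CC3)C=CC[C@]2(C)[C@@]1(O)C=C | intermediate
10 | 7α,8α-epoxy-9β-vinyl-8β,10β-dimethyl-4-spirocyclopropyl-cis-octal-2-ene-6α,9α-diol | O1[C@]2(C)[C@H]1[C@H](O)[C@@H]3C4(CC4)C=CC[C@]3(C)[C@@]2(O)C=C | intermediate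
11 | 9β-vinyl-8β,10β-dimethyl-4-spirocyclopropyl-cis-octal-2-ene-6α,8α,9α-triol | O[C@]1(C)C[C@H](O)[C@@H]2C3(CC3)C=CC[C@]2(C)[C@@]1(O)C=C | intermediate
12 | 2-bromoprop-2-en-1-ol | OCC(Br)=C | starting material
13 | B-alkyl-9-BBN adduct of 11 (boron on C12; hydroxyls drawn free) | O[C@]1(C)C[C@H](O)[C@@H]2C3(CC3)C=CC[C@]2(C)[C@@]1(O)CCB1C2CCCC1CCC2 | intermediate (not isolated)
14 | 15-nor-4-spirocyclopropyl-5β-labda-2,13(16)-diene-6α,8α,9α,14-tetraol | O[C@]1(C)C[C@H](O)[C@@H]2C3(CC3)C=CC[C@]2(C)[C@@]1(O)CCC(=C)CO | intermediate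
15 | 13,16-epoxide of 14 (both C13 epimers) | O[C@]1(C)C[C@H](O)[C@@H]2C3(CC3)C=CC[C@]2(C)[C@@]1(O)CCC1(CO)CO1 | intermediate (not isolated)
16 | 9α,13-epoxy-15-nor-4-spirocyclopropyl-5β-labd-2-ene-6α,8α,14,16-tetraol | O[C@]1(C)C[C@H](O)[C@@H]2C3(CC3)C=CC[C@]2(C)[C@@]12CCC(CO)(CO)O2 | intermediate
17 | 2,3-dihydro derivative of 16 (cyclopropane intact) | O[C@]1(C)C[C@H](O)[C@@H]2C3(CC3)CCC[C@]2(C)[C@@]12CCC(CO)(CO)O2 | intermediate (not isolated)
18 | 9α,13-epoxy-15-nor-5β-labdane-6α,8α,14,16-tetraol | O[C@]1(C)C[C@H](O)[C@@H]2C(C)(C)CCC[C@]2(C)[C@@]12CCC(CO)(CO)O2 | intermediate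
19 | (13S)-16-acetoxy-9α,13-epoxy-15-nor-5β-labdane-6α,8α,14-triol | O[C@]1(C)C[C@H](O)[C@@H]2C(C)(C)CCC[C@]2(C)[C@@]12CC[C@@](COC(C)=O)(CO)O2 | intermediate
20 | 16-acetoxy-6α,8α-dihydroxy-9α,13-epoxy-15-nor-5β-labdan-14-al (C13 spatially as in 19) | O[C@]1(C)C[C@H](O)[C@@H]2C(C)(C)CCC[C@]2(C)[C@@]12CC[C@@](COC(C)=O)(C=O)O2 | intermediate
21 | (13S)-9α,13-epoxy-5β-labd-14-yne-6α,8α,16-triol | O[C@]1(C)C[C@H](O)[C@@H]2C(C)(C)CCC[C@]2(C)[C@@]12CC[C@@](CO)(C#C)O2 | intermediate
22 | (13S)-16-(tert-butyldimethylsilyloxy)-9α,13-epoxy-5β-labd-14-yne-6α,8α-diol | O[C@]1(C)C[C@H](O)[C@@H]2C(C)(C)CCC[C@]2(C)[C@@]12CC[C@@](CO[Si](C)(C)C(C)(C)C)(C#C)O2 | intermediate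
23 | (13S)-16-(tert-butyldimethylsilyloxy)-8α-hydroxy-9α,13-epoxy-5β-labd-14-yn-6-one | O[C@]1(C)CC(=O)[C@@H]2C(C)(C)CCC[C@]2(C)[C@@]12CC[C@@](CO[Si](C)(C)C(C)(C)C)(C#C)O2 | intermediate
24 | 6,8α-bis(trimethylsilyloxy)-16-(tert-butyldimethylsilyloxy)-9α,13-epoxy-5β-labd-6-en-14-yne | C[Si](C)(C)O[C@]1(C)C=C(O[Si](C)(C)C)[C@@H]2C(C)(C)CCC[C@]2(C)[C@@]12CC[C@@](CO[Si](C)(C)C(C)(C)C)(C#C)O2 | intermediate
25 | 7β,8α-bis(trimethylsilyloxy)-16-(tert-butyldimethylsilyloxy)-9α,13-epoxy-5β-labd-14-yn-6-one | C[Si](C)(C)O[C@]1(C)[C@@H](O[Si](C)(C)C)C(=O)[C@@H]2C(C)(C)CCC[C@]2(C)[C@@]12CC[C@@](CO[Si](C)(C)C(C)(C)C)(C#C)O2 | intermediate (not isolated)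
26 | 7β,8α-dihydroxy-16-(tert-butyldimethylsilyloxy)-9α,13-epoxy-5β-labd-14-yn-6-one | O[C@]1(C)[C@@H](O)C(=O)[C@@H]2C(C)(C)CCC[C@]2(C)[C@@]12CC[C@@](CO[Si](C)(C)C(C)(C)C)(C#C)O2 | intermediate
27 | 8α-hydroxy-7β,16-bis(tert-butyldimethylsilyloxy)-9α,13-epoxy-5β-labd-14-yn-6-one | O[C@]1(C)[C@@H](O[Si](C)(C)C(C)(C)C)C(=O)[C@@H]2C(C)(C)CCC[C@]2(C)[C@@]12CC[C@@](CO[Si](C)(C)C(C)(C)C)(C#C)O2 | intermediate
28 | 8α-acetoxy-7β,16-bis(tert-butyldimethylsilyloxy)-9α,13-epoxy-5β-labd-14-yn-6-one | CC(=O)O[C@]1(C)[C@@H](O[Si](C)(C)C(C)(C)C)C(=O)[C@@H]2C(C)(C)CCC[C@]2(C)[C@@]12CC[C@@](CO[Si](C)(C)C(C)(C)C)(C#C)O2 | intermediate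
29 | (13S)-8α-acetoxy-7β,16-dihydroxy-9α,13-epoxy-5β-labd-14-yn-6-one | CC(=O)O[C@]1(C)[C@@H](O)C(=O)[C@@H]2C(C)(C)CCC[C@]2(C)[C@@]12CC[C@@](CO)(C#C)O2 | intermediate
30 | (5R,7R,8R,9S,10S,13S)-8α-acetoxy-7β-hydroxy-9α,13;15,16-diepoxy-5β-labd-14-en-6-one (CNP0275274.1) | CC(=O)O[C@]1(C)[C@@H](O)C(=O)[C@@H]2C(C)(C)CCC[C@]2(C)[C@@]12CC[C@@]1(C=COC1)O2 | target

## Step count and risks

Total step count: 20. Longest linear sequence: 20 steps (1/2 → 30).

**Step 2 (enantioselective Diels–Alder with an unusual 1,1-disubstituted diene).** Reactivity, regiocontrol or ee may fall short, and the sense of induction for the named catalyst enantiomer must be confirmed. Fallback, setting out from 4 and 5: run the cycloaddition with BF3·OEt2 (CH2Cl2, −78 °C), which gives the same Lewis-acid-controlled orientation but racemic material, i.e. 6 together with ent-enedione F1. Luche reduction as in step 3 then gives 7 together with ent-alcohol F2. A lipase-catalysed kinetic resolution (Candida antarctica lipase B, vinyl acetate, MTBE, 30 °C) acetylates the (6R)-alcohol preferentially (Kazlauskas rule: large C5 side, medium C7 side) to ent-acetate F3, which is removed by chromatography. Unreacted 7 rejoins the route at compound 7.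

**Step 10 (lipase desymmetrisation of the diastereotopic CH2OH arms).** The degree and sense of selectivity are not predictable for this substrate and must be found by screening. Fallback, setting out from 14: Sharpless asymmetric epoxidation (Ti(OiPr)4, D-(–)-diethyl tartrate, t-BuOOH, 4 Å MS, CH2Cl2, −20 °C) gives (13R)-epoxy alcohol F4 under reagent control. TBSCl/imidazole gives epoxy silyl ether F5. CSA (cat., CH2Cl2) gives spiro-oxolane F6 by 5-exo opening with inversion at C13. H2/PtO2 (EtOH, then AcOH) gives gem-dimethyl silyl ether F7. Ac2O/pyridine at 0 °C acetylates the primary hydroxyl to acetate silyl ether F8. HF·pyridine removes the silyl group and returns the route to compound 19.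

**Step 18 (acetylation of a very hindered tertiary hydroxyl β to a ketone).** The reaction may stall, or elimination may compete. Fallback, setting out from 23 and bypassing steps 15–18: Burgess reagent (benzene, 50 °C) dehydrates the β-hydroxy ketone to Δ7-enone F9. Nucleophilic (Weitz–Scheffer) epoxidation with t-BuOOH/DBU, on the convex face anti to the C9–O bond, gives 7β,8β-epoxy ketone F10. AcOH with catalytic BF3·OEt2 opens the epoxide at tertiary C8 with inversion to give 8α-acetoxy-7β-hydroxy ketone F11. HF·pyridine removes the silyl group and returns the route to compound 29.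

## Further compounds

F1 | step 2 | (5S,10R)-enedione (enantiomer of 6) | CC1=CC(=O)[C@H]2C3(CC3)C=CC[C@@]2(C)C1=O
F2 | step 2 | (5S,6R,10R)-6-hydroxy enone (enantiomer of 7) | CC1=C[C@@H](O)[C@H]2C3(CC3)C=CC[C@@]2(C)C1=O
F3 | step 2 | 6-O-acetate of the enantiomer of 7 | CC1=C[C@@H](OC(C)=O)[C@H]2C3(CC3)C=CC[C@@]2(C)C1=O
F4 | step 10 | (13R)-13,16-epoxide of 14 | O[C@]1(C)C[C@H](O)[C@@H]2C3(CC3)C=CC[C@]2(C)[C@@]1(O)CC[C@@]1(CO)CO1
F5 | step 10 | 14-O-TBS ether of F4 | O[C@]1(C)C[C@H](O)[C@@H]2C3(CC3)C=CC[C@]2(C)[C@@]1(O)CC[C@@]1(CO[Si](C)(C)C(C)(C)C)CO1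
F6 | step 10 | 14-(tert-butyldimethylsilyloxy)-9α,13-epoxy-15-nor-4-spirocyclopropyl-5β-labd-2-ene-6α,8α,16-triol | O[C@]1(C)C[C@H](O)[C@@H]2C3(CC3)C=CC[C@]2(C)[C@@]12CC[C@@](CO)(CO[Si](C)(C)C(C)(C)C)O2
F7 | step 10 | 14-(tert-butyldimethylsilyloxy)-9α,13-epoxy-15-nor-5β-labdane-6α,8α,16-triol | O[C@]1(C)C[C@H](O)[C@@H]2C(C)(C)CCC[C@]2(C)[C@@]12CC[C@@](CO)(CO[Si](C)(C)C(C)(C)C)O2
F8 | step 10 | 16-acetoxy-14-(tert-butyldimethylsilyloxy)-9α,13-epoxy-15-nor-5β-labdane-6α,8α-diol | O[C@]1(C)C[C@H](O)[C@@H]2C(C)(C)CCC[C@]2(C)[C@@]12CC[C@@](COC(C)=O)(CO[Si](C)(C)C(C)(C)C)O2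
F9 | step 18 | 16-(tert-butyldimethylsilyloxy)-9α,13-epoxy-5β-labd-7-en-14-yn-6-one | CC1=CC(=O)[C@@H]2C(C)(C)CCC[C@]2(C)[C@@]12CC[C@@](CO[Si](C)(C)C(C)(C)C)(C#C)O2
F10 | step 18 | 7β,8β-epoxy-16-(tert-butyldimethylsilyloxy)-9α,13-epoxy-5β-labd-14-yn-6-one | O1[C@@]2(C)[C@@H]1C(=O)[C@@H]3C(C)(C)CCC[C@]3(C)[C@@]24CC[C@@](CO[Si](C)(C)C(C)(C)C)(C#C)O4
F11 | step 18 | 8α-acetoxy-7β-hydroxy-16-(tert-butyldimethylsilyloxy)-9α,13-epoxy-5β-labd-14-yn-6-one | CC(=O)O[C@]1(C)[C@@H](O)C(=O)[C@@H]2C(C)(C)CCC[C@]2(C)[C@@]12CC[C@@](CO[Si](C)(C)C(C)(C)C)(C#C)O2
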